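Ring C is disconnected at O1–C2 and C2–C3. C3 and C4, with rings A and D, are carried as a 1,1-diarylethylene in which ring A holds the free O1 hydroxyl ortho to the alkene; C2 and ring B arrive as a 4-oxygenated benzaldehyde. In one operation a chiral confined Brønsted acid condenses the two, closes ring C through both bonds, sets C2 and leaves a 4-aryl-2H-chromene. The step exploits the ortho relationship between O1 on ring A and the C3=C4 unit that C4 shares with ring D. The ethylene comes from aryl-metal addition to a protected 2-hydroxyacetophenone; hydrogenation (sets C4, frees the phenols) and Houben–Hoesch lauroylation of ring D follow.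

Key step: step 6

Remark: which antipode of the confined acid gives the (S)-chromene cannot be predicted with confidence; the sense of induction is to be established on a first run.
Remark: in step 7 the saturation of C3=C4 and the five hydrogenolyses need not follow a fixed order, so no single intermediate is numbered there.

Step 1
Reactants: 1 1,3,5-tris(benzyloxy)benzene
Product: 2 2-bromo-1,3,5-tris(benzyloxy)benzene
Conditions: NBS (1.0 equiv), CH2Cl2, −78 → 0 °C
Reagents that add atoms: N-bromosuccinimide, O=C1CCC(=O)N1Br
Why: Electrophilic aromatic bromination; the three open ring positions of the symmetric triether are equivalent and the first bromine slows a second substitution, so one equivalent of NBS at low temperature should stop at the monobromide.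

Step 2
Reactants: 3 1-[4-(benzyloxy)-2-hydroxyphenyl]ethan-1-one
Product: 4 1-[4-(benzyloxy)-2-(methoxymethoxy)phenyl]ethan-1-one
Conditions: NaH, MOMCl, DMF, 0 °C → rt
Reagents that add atoms: chloromethyl methyl ether, COCCl
Why: Williamson-type O-alkylation of the sodium phenoxide masks the acidic chelated phenol, which would otherwise consume and deactivate the aryl-metal reagent of step 3, as an acetal that tolerates organometallics and leaves under mild acid.

Step 3
Reactants: 2 2-bromo-1,3,5-tris(benzyloxy)benzene; 4 1-[4-(benzyloxy)-2-(methoxymethoxy)phenyl]ethan-1-one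
Product: 7 rac-1-[4-(benzyloxy)-2-(methoxymethoxy)phenyl]-1-[2,4,6-tris(benzyloxy)phenyl]ethan-1-ol, via aryllithium 5 (not isolated), via arylcerium dichloride 6 (not isolated)
Conditions: 2, n-BuLi, THF, −78 °C; CeCl3 (anhydrous), −78 °C; then 4, −78 → −20 °C; H2O
Reagents that add atoms: none
Why: Bromine–lithium exchange (faster at −78 °C than benzylic deprotonation of the benzyl ethers) and transmetalation to the weakly basic organocerium reagent should give clean 1,2-addition to the enolisable methyl ketone; the tertiary carbinol centre forms racemic and is erased in step 4.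

Step 4
Reactants: 7 rac-1-[4-(benzyloxy)-2-(methoxymethoxy)phenyl]-1-[2,4,6-tris(benzyloxy)phenyl]ethan-1-ol
Product: 9 5-(benzyloxy)-2-{1-[2,4,6-tris(benzyloxy)phenyl]ethenyl}phenol, via diarylethylene MOM ether 8 (not isolated)
Conditions: HCl (1 M in MeOH), THF, 40 °C
Reagents that add atoms: none
Why: E1 dehydration of the doubly benzylic tertiary alcohol (the methyl group holds the only β-hydrogens, so only the 1,1-diarylethylene can form) is followed in the same acidic methanol by methanolysis of the phenolic MOM acetal, conditions under which the benzyl ethers are stable.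

Step 5
Reactants: 10 4-hydroxybenzaldehyde
Product: 11 benzyl 4-formylphenyl carbonate
Conditions: CbzCl, Et3N, CH2Cl2, 0 °C → rt
Reagents that add atoms: benzyl chloroformate, O=C(Cl)OCc1ccccc1
Why: O-acylation of the phenol by the chloroformate turns the para oxygen into an electron-poor carbonate, which makes the aldehyde more electrophilic, makes later cation formation at C2 harder, and is still removed by hydrogenolysis together with the benzyl ethers.

Step 6
Reactants: 9 5-(benzyloxy)-2-{1-[2,4,6-tris(benzyloxy)phenyl]ethenyl}phenol; 11 benzyl 4-formylphenyl carbonate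
Product: 15 benzyl 4-{(2S)-7-(benzyloxy)-4-[2,4,6-tris(benzyloxy)phenyl]-2H-chromen-2-yl}phenyl carbonate, via hemiacetal 12 (not isolated), via oxocarbenium ion 13 (not isolated), via chroman-4-yl cation 14 (not isolated)
Conditions: iIDP acid [imino-imidodiphosphate, two like-configured 3,3′-bis(2,4,6-triethylphenyl)-BINOL units on P(=O)–NH–P(=NSO2CF3)] (5 mol %, the enantiomer that delivers the (S)-chromene), 5 Å MS, toluene, −40 °C
Reagents that add atoms: none
Why: Proposed new method: the confined acid should turn phenol 9 and aldehyde 11 into hemiacetal 12 and ionise it to the O-aryl oxocarbenium ion 13 (O1–C2), held as a contact ion pair in the chiral pocket; the terminal alkene carbon C3 then attacks C2 (C2–C3), which closes ring C and leaves cation 14 at C4, stabilised by O1 (ortho) and the 7-benzyloxy group (para) of ring A, and loss of a proton from C3 gives the 2H-chromene. The closest known reaction types are the confined-acid-catalysed asymmetric Prins cyclisation and oxa-Pictet–Spengler reaction of aldehydes with aliphatic alcohols, and the chiral-anion-directed closure of a phenol onto an allyl cation that gives 2H-chromenes; a phenol as oxygen partner combined with a 1,1-diarylethylene as π-nucleophile has not been shown. Ring C closes in the 6-endo-trig mode, because attack through the CH2 terminus is the only Markovnikov option and places the charge on the diaryl-substituted carbon. The one new stereocentre, C2, is under catalyst control: the chiral counter-anion leaves one face of the oxocarbenium carbon open to the tethered alkene, and if the alkene should add to the acid-bound aldehyde before O1 does, ionisation of the resulting allylic alcohol and O1–C2 closure pass through the same kind of chiral ion pair to the same product. The step needs the intramolecular closure to outrun Friedel–Crafts attack of ring D on the aldehyde and needs the product not to re-ionise at C2; the O1–C2 tether, the twisted and hindered ring D, the fact that cation 14 has β-hydrogens only at C3 (one alkene isomer), the electron-poor carbonate on ring B, the sieves and the low temperature are meant to secure both.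

Step 7
Reactants: 15 benzyl 4-{(2S)-7-(benzyloxy)-4-[2,4,6-tris(benzyloxy)phenyl]-2H-chromen-2-yl}phenyl carbonate
Product: 16 (2S,4S)-2-(4-hydroxyphenyl)-4-(2,4,6-trihydroxyphenyl)-3,4-dihydro-2H-chromen-7-ol
Conditions: H2 (1 atm), 10% Pd/C, THF/MeOH, rt
Reagents that add atoms: none
Why: Heterogeneous catalytic hydrogenation should add both hydrogens to C3=C4 from the face opposite the C2 aryl group (ring B shields its own face of the half-chair), which sets C4 as S with ring D cis to ring B, while the same catalyst hydrogenolyses the four benzyl ethers and the benzyl carbonate, the latter with loss of CO2.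

Step 8
Reactants: 16 (2S,4S)-2-(4-hydroxyphenyl)-4-(2,4,6-trihydroxyphenyl)-3,4-dihydro-2H-chromen-7-ol; 17 dodecanenitrile
Product: 19 1-{2,4,6-trihydroxy-3-[(2S,4S)-7-hydroxy-2-(4-hydroxyphenyl)-3,4-dihydro-2H-chromen-4-yl]phenyl}dodecan-1-one, via ketiminium chloride 18 (not isolated)
Conditions: ZnCl2, HCl (g), Et2O/1,4-dioxane, 0 °C → rt; then H2O, 60 °C
Reagents that add atoms: water, O
Why: Houben–Hoesch acylation: the HCl/ZnCl2-activated nitrile should attack the phloroglucinol ring D, by far the most nucleophilic ring and one whose two open positions lead to the same product, the ketiminium salt protects that ring from a second acylation, and mild aqueous hydrolysis releases the aryl ketone without touching C2 or C4.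

Compound list
1 | 1,3,5-tris(benzyloxy)benzene | c1c(OCc2ccccc2)cc(OCc2ccccc2)cc1OCc1ccccc1 | starting material
2 | 2-bromo-1,3,5-tris(benzyloxy)benzene | Brc1c(OCc2ccccc2)cc(OCc2ccccc2)cc1OCc1ccccc1 | intermediate
3 | 1-[4-(benzyloxy)-2-hydroxyphenyl]ethan-1-one | CC(=O)c1ccc(OCc2ccccc2)cc1O | starting material
4 | 1-[4-(benzyloxy)-2-(methoxymethoxy)phenyl]ethan-1-one | CC(=O)c1ccc(OCc2ccccc2)cc1OCOC | intermediate
5 | [2,4,6-tris(benzyloxy)phenyl]lithium (not isolated) | [Li]c1c(OCc2ccccc2)cc(OCc2ccccc2)cc1OCc1ccccc1 | intermediate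
6 | dichloro[2,4,6-tris(benzyloxy)phenyl]cerium (not isolated) | Cl[Ce](Cl)c1c(OCc2ccccc2)cc(OCc2ccccc2)cc1OCc1ccccc1 | intermediate
7 | rac-1-[4-(benzyloxy)-2-(methoxymethoxy)phenyl]-1-[2,4,6-tris(benzyloxy)phenyl]ethan-1-ol | CC(O)(c1ccc(OCc2ccccc2)cc1OCOC)c1c(OCc2ccccc2)cc(OCc2ccccc2)cc1OCc1ccccc1 | intermediate
8 | 4-(benzyloxy)-2-(methoxymethoxy)-1-{1-[2,4,6-tris(benzyloxy)phenyl]ethenyl}benzene (not isolated) | C=C(c1ccc(OCc2ccccc2)cc1OCOC)c1c(OCc2ccccc2)cc(OCc2ccccc2)cc1OCc1ccccc1 | intermediate
9 | 5-(benzyloxy)-2-{1-[2,4,6-tris(benzyloxy)phenyl]ethenyl}phenol | C=C(c1ccc(OCc2ccccc2)cc1O)c1c(OCc2ccccc2)cc(OCc2ccccc2)cc1OCc1ccccc1 | intermediate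
10 | 4-hydroxybenzaldehyde | O=Cc1ccc(O)cc1 | starting material
11 | benzyl 4-formylphenyl carbonate | O=Cc1ccc(OC(=O)OCc2ccccc2)cc1 | intermediate
12 | hemiacetal of 9 and 11, benzyl 4-[(5-(benzyloxy)-2-{1-[2,4,6-tris(benzyloxy)phenyl]ethenyl}phenoxy)(hydroxy)methyl]phenyl carbonate, both configurations at the hemiacetal carbon (not isolated) | OC(Oc1cc(OCc2ccccc2)ccc1C(=C)c1c(OCc2ccccc2)cc(OCc2ccccc2)cc1OCc1ccccc1)c1ccc(OC(=O)OCc2ccccc2)cc1 | intermediate
13 | O-aryl oxocarbenium ion formed from 12 by loss of hydroxide, cation of the ion pair with the catalyst anion (not isolated) | C=C(c1ccc(OCc2ccccc2)cc1[O+]=Cc1ccc(OC(=O)OCc2ccccc2)cc1)c1c(OCc2ccccc2)cc(OCc2ccccc2)cc1OCc1ccccc1 | intermediate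
14 | (2S)-7-(benzyloxy)-2-{4-[(benzyloxycarbonyl)oxy]phenyl}-4-[2,4,6-tris(benzyloxy)phenyl]chroman-4-ylium, cation of the ion pair with the catalyst anion (not isolated) | c1(OCc5ccccc5)cc(OCc5ccccc5)cc(OCc5ccccc5)c1[C+]2C[C@@H](c3ccc(OC(=O)OCc4ccccc4)cc3)Oc3cc(OCc4ccccc4)ccc32 | intermediate
15 | benzyl 4-{(2S)-7-(benzyloxy)-4-[2,4,6-tris(benzyloxy)phenyl]-2H-chromen-2-yl}phenyl carbonate | c1(OCc5ccccc5)cc(OCc5ccccc5)cc(OCc5ccccc5)c1C2=C[C@@H](c3ccc(OC(=O)OCc4ccccc4)cc3)Oc3cc(OCc4ccccc4)ccc32 | intermediate
16 | (2S,4S)-2-(4-hydroxyphenyl)-4-(2,4,6-trihydroxyphenyl)-3,4-dihydro-2H-chromen-7-ol (rings B and D cis) | Oc1cc(O)c([C@H]2C[C@@H](c3ccc(O)cc3)Oc3cc(O)ccc32)c(O)c1 | intermediate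
17 | dodecanenitrile | CCCCCCCCCCCC#N | starting material
18 | 1-{2,4,6-trihydroxy-3-[(2S,4S)-7-hydroxy-2-(4-hydroxyphenyl)-3,4-dihydro-2H-chromen-4-yl]phenyl}dodecan-1-iminium chloride (not isolated) | CCCCCCCCCCCC(=[NH2+])c1c(O)cc(O)c([C@H]2C[C@@H](c3ccc(O)cc3)Oc3cc(O)ccc32)c1O.[Cl-] | intermediate
19 | 1-{2,4,6-trihydroxy-3-[(2S,4S)-7-hydroxy-2-(4-hydroxyphenyl)-3,4-dihydro-2H-chromen-4-yl]phenyl}dodecan-1-one | CCCCCCCCCCCC(=O)c1c(O)cc(O)c([C@H]2C[C@@H](c3ccc(O)cc3)Oc3cc(O)ccc32)c1O | target

Total step count: 8.
Longest linear sequence: 6 steps (steps 1 or 2, then 3, 4, 6, 7, 8).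

Steps most likely to fail

Step 6 (proposed method). Several processes could defeat it:
- reversible ionisation of the O1–C2 bond of the product, which would erode the configuration at C2;
- weak face discrimination at the oxocarbenium carbon;
- intermolecular Friedel–Crafts attack of ring D on the aldehyde;
- acid-induced dimerisation of the diarylethylene;
- hydride loss from C2 of the product towards a benzopyrylium salt.

The fallback uses known chemistry, sets out from acetophenone 3 and comes back to the route at 16. Claisen–Schmidt condensation of 3 with commercial 4-(benzyloxy)benzaldehyde (O=Cc1ccc(OCc2ccccc2)cc1; KOH, EtOH, rt) should give the chalcone (E)-1-[4-(benzyloxy)-2-hydroxyphenyl]-3-[4-(benzyloxy)phenyl]prop-2-en-1-one F1. 1,2-Addition of an excess of the arylcerium reagent 6 (from bromide 2 as in step 3; one equivalent is spent on the phenol) should give the allylic alcohol rac-(E)-1-[4-(benzyloxy)-2-hydroxyphenyl]-3-[4-(benzyloxy)phenyl]-1-[2,4,6-tris(benzyloxy)phenyl]prop-2-en-1-ol F2. A chiral BINOL-derived N-triflylphosphoramide (3,3′-bis(2,4,6-triisopropylphenyl) groups, the antipode that leads to S; toluene, −78 °C) ionises F2 to an allyl cation paired with the chiral anion. The phenol closes onto it in an asymmetric intramolecular allylic substitution, a known type of enantioselective 2H-chromene synthesis. This should give (2S)-7-(benzyloxy)-2-[4-(benzyloxy)phenyl]-4-[2,4,6-tris(benzyloxy)phenyl]-2H-chromene F3, which is hydrogenated under the conditions of step 7 to 16.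

Step 8. The acylation may stray onto ring A. Acid may also cleave the C4–ring D bond heterolytically (the C4 cation is stabilised by O1 and the 7-hydroxyl) or the O1–C2 bond (assisted by the free 4′-hydroxyl), which would scramble C4 or C2. The fallback acylates before deprotection; it sets out from 15 and comes back at the target 19. The benzyl-protected cis-chroman F4 (made from 15 as described for step 7 below) is treated with dodecanoic acid (CCCCCCCCCCCC(=O)O) and trifluoroacetic anhydride (CH2Cl2, 0 °C). This mixed-anhydride Friedel–Crafts acylation reaches only very electron-rich arenes, so the tris(benzyloxy) ring D should react while ring B is switched off by its carbonate. It should give benzyl 4-{(2S,4S)-7-(benzyloxy)-4-[2,4,6-tris(benzyloxy)-3-dodecanoylphenyl]-3,4-dihydro-2H-chromen-2-yl}phenyl carbonate F5. Hydrogenolysis (H2, Pd/C, THF/MeOH) then gives 19, the chelated aryl ketone being slow to reduce.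

Step 7. The allylic, benzylic O1–C2 bond may be hydrogenolysed before the alkene is saturated. Face discrimination at C4 may be insufficient, or C2 may erode if the 4′-oxygen is unmasked while C3=C4 is still present. The fallback separates the two events and changes the mechanism of the reduction; it sets out from 15 and comes back at 16. Ionic hydrogenation (Et3SiH, CF3CO2H, CH2Cl2, −40 °C) protonates C3 and delivers hydride to the C4 cation on the face anti to ring B, the carbonate on ring B holding the O1–C2 bond against ionisation. It should give benzyl 4-{(2S,4S)-7-(benzyloxy)-4-[2,4,6-tris(benzyloxy)phenyl]-3,4-dihydro-2H-chromen-2-yl}phenyl carbonate F4. Hydrogenolysis (H2, Pd/C) then has only O-benzyl groups to cleave and gives 16.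

Further compounds
F1 | step 6 | (E)-1-[4-(benzyloxy)-2-hydroxyphenyl]-3-[4-(benzyloxy)phenyl]prop-2-en-1-one | O=C(/C=C/c1ccc(OCc2ccccc2)cc1)c1ccc(OCc2ccccc2)cc1O
F2 | step 6 | rac-(E)-1-[4-(benzyloxy)-2-hydroxyphenyl]-3-[4-(benzyloxy)phenyl]-1-[2,4,6-tris(benzyloxy)phenyl]prop-2-en-1-ol | OC(/C=C/c1ccc(OCc2ccccc2)cc1)(c1ccc(OCc2ccccc2)cc1O)c1c(OCc2ccccc2)cc(OCc2ccccc2)cc1OCc1ccccc1
F3 | step 6 | (2S)-7-(benzyloxy)-2-[4-(benzyloxy)phenyl]-4-[2,4,6-tris(benzyloxy)phenyl]-2H-chromene | c1(OCc5ccccc5)cc(OCc5ccccc5)cc(OCc5ccccc5)c1C2=C[C@@H](c3ccc(OCc4ccccc4)cc3)Oc3cc(OCc4ccccc4)ccc32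
F4 | step 7 | benzyl 4-{(2S,4S)-7-(benzyloxy)-4-[2,4,6-tris(benzyloxy)phenyl]-3,4-dihydro-2H-chromen-2-yl}phenyl carbonate | c1(OCc5ccccc5)cc(OCc5ccccc5)cc(OCc5ccccc5)c1[C@H]2C[C@@H](c3ccc(OC(=O)OCc4ccccc4)cc3)Oc3cc(OCc4ccccc4)ccc32
F5 | step 8 | benzyl 4-{(2S,4S)-7-(benzyloxy)-4-[2,4,6-tris(benzyloxy)-3-dodecanoylphenyl]-3,4-dihydro-2H-chromen-2-yl}phenyl carbonate | CCCCCCCCCCCC(=O)c1c(OCc2ccccc2)cc(OCc2ccccc2)c([C@H]2C[C@@H](c3ccc(OC(=O)OCc4ccccc4)cc3)Oc3cc(OCc4ccccc4)ccc32)c1OCc1ccccc1
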